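**Plan**

Locants: oxane ring O1–C2(CH3)(OH)–C3(Br)–C4–C5–C6. The side chain on C5 is C7(CH3)(Cl)–C8=C9(Br).
Retrosynthesis: O1–C2, C3–Br and C2–OH are cut together (oxane → acyclic chloro-olefin alcohol). Then come C8=C9 (bromo-olefination), C7–Cl and C7–CH3 (enolate chemistry on a temporary γ-lactone C8–C7–C5–C6–O), and last C4–C5 (auxiliary-controlled alkylation of a succinate).
Enabling feature: in the ring the hemiketal carbon C2 stands next to C3–Br. This is the adduct of Br+ and oxygen across a C2=C3 π bond at the ketone oxidation level. Every ring substituent is equatorial except the anomeric OH, so chair-controlled closure and thermodynamic preference point to the same isomer.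
Forward: succinate and 1,3-dichlorobutene give the C2–C8 chain. The temporary lactone closes, takes up CH3 and Cl, and is opened by reduction/olefination, which frees the C6 hydroxyl. The oxane, the only ring of the target, closes last by a Br+-triggered oxacyclisation modelled on the bromoperoxidase chemistry presumed for red-algal bromo-oxanes.
Stereochemistry: C5 comes from (S)-4-benzyloxazolidinone, C7 from C5 (Cl+ anti to the side chain on the lactone enolate), C3 from C5 (chair, anti addition), C2 from the anomeric effect, and (E)-C8=C9 from the Takai reaction.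
Helpers: the vinylic chlorine on C2 steers Br to C3, makes C2 the cationic terminus and leaves as chloride in the key step. The lactone ring is taken apart in steps 6 and 7.

Key step: step 8

Assumption: 1,3-dichlorobut-2-ene is used as its (Z)-isomer. The commercial E/Z mixture would lead to the same target, because the chlorine on C2 and the C2=C3 geometry are both lost in step 8.

Step 1
Reactants: 1 4-tert-butoxy-4-oxobutanoic acid (mono-tert-butyl succinate); 2 (4S)-4-benzyl-1,3-oxazolidin-2-one
Product: 4 tert-butyl 4-[(4S)-4-benzyl-2-oxo-1,3-oxazolidin-3-yl]-4-oxobutanoate, via mixed anhydride 3 (not isolated)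
Conditions: PivCl, Et3N, THF, −20 °C; then LiCl, 2, −20 °C → rt
Reagents that add atoms: pivaloyl chloride CC(C)(C)C(=O)Cl (its acyl group stays in 3 only)
Why: N-Acylation of an oxazolidinone through a mixed pivalic anhydride (LiCl/Et3N variant) should transfer only the unhindered succinyl carbonyl group of 3 and touches no stereocenter.

Step 2
Reactants: 4 tert-butyl 4-[(4S)-4-benzyl-2-oxo-1,3-oxazolidin-3-yl]-4-oxobutanoate; 5 (Z)-1,3-dichlorobut-2-ene
Product: 8 tert-butyl (3S,5Z)-3-{[(4S)-4-benzyl-2-oxo-1,3-oxazolidin-3-yl]carbonyl}-6-chlorohept-5-enoate, via allylic iodide 6 (not isolated), via sodium enolate 7 (not isolated)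
Conditions: 5, NaI, THF, rt (→ 6); separately 4, NaHMDS, THF, −78 °C (→ 7); then 6 added, −78 → −40 °C
Reagents that add atoms: sodium iodide [Na+].[I-] (iodine in 6 only); sodium hexamethyldisilazide C[Si](C)(C)[N-][Si](C)(C)C.[Na+] (sodium in 7 only)
Why: Evans asymmetric alkylation: NaHMDS removes only the more acidic imide α-proton to give the chelated (Z)-enolate 7, whose face opposite to the benzyl group displaces the allylic iodide of 6 (made by Finkelstein exchange; the vinylic C–Cl is inert to SN2) and thereby sets C5 as (3S) in 8.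

Step 3
Reactants: 8 tert-butyl (3S,5Z)-3-{[(4S)-4-benzyl-2-oxo-1,3-oxazolidin-3-yl]carbonyl}-6-chlorohept-5-enoate
Product: 10 (4S)-4-[(2Z)-3-chlorobut-2-en-1-yl]oxolan-2-one, via hydroxy ester 9 (not isolated)
Conditions: LiBH4, THF, 0 °C; aq. work-up; crude in CH2Cl2, TFA, 0 °C → rt
Reagents that add atoms: none
Why: LiBH4 reduces the activated imide carbonyl group in preference to the tert-butyl ester and releases the auxiliary (reductive auxiliary cleavage), and TFA then removes isobutene from 9 so that the γ-hydroxy acid lactonises to the temporary ring, C5 being untouched because no enolisable carbonyl group remains next to it.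

Step 4
Reactants: 10 (4S)-4-[(2Z)-3-chlorobut-2-en-1-yl]oxolan-2-one
Product: 12 (3S,4S)-4-[(2Z)-3-chlorobut-2-en-1-yl]-3-methyloxolan-2-one (trans), via lithium enolate 11 (not isolated)
Conditions: LDA, THF, −78 °C; then MeI, −78 → −40 °C
Reagents that add atoms: iodomethane CI; lithium diisopropylamide CC(C)[N-]C(C)C.[Li+] (lithium in 11 only)
Why: Alkylation of a γ-lactone enolate: MeI should enter anti to the C5 side chain to give the trans lactone, although the ratio is of no consequence because C7 is made planar again in step 5.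

Step 5
Reactants: 12 (3S,4S)-4-[(2Z)-3-chlorobut-2-en-1-yl]-3-methyloxolan-2-one
Product: 14 (3S,4R)-3-chloro-4-[(2Z)-3-chlorobut-2-en-1-yl]-3-methyloxolan-2-one (Cl trans and CH3 cis to the side chain), via lithium enolate 13 (not isolated)
Conditions: LDA, THF, −78 °C; then C2Cl6, THF, −78 °C
Reagents that add atoms: hexachloroethane ClC(Cl)(Cl)C(Cl)(Cl)Cl; lithium diisopropylamide CC(C)[N-]C(C)C.[Li+] (lithium in 13 only)
Why: Electrophilic α-chlorination of a lactone enolate with a positive-halogen donor: the flat, tetrasubstituted enolate 13 is shielded on one face by the neighbouring C5 side chain, so chlorine should be taken up on the opposite face, which is (S)-C7, and the product has no α-hydrogen through which it could epimerise.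

Step 6
Reactants: 14 (3S,4R)-3-chloro-4-[(2Z)-3-chlorobut-2-en-1-yl]-3-methyloxolan-2-one
Product: 15 (3S,4R)-3-chloro-4-[(2Z)-3-chlorobut-2-en-1-yl]-3-methyloxolan-2-ol (lactol; mixture of anomers at C2 of the oxolane)
Conditions: DIBAL-H (1.1 equiv), CH2Cl2, −78 °C; Rochelle salt work-up
Reagents that add atoms: none
Why: Partial reduction of a lactone with DIBAL-H at −78 °C should stop at the aluminium hemiacetal and give the lactol on work-up, the tertiary and vinylic C–Cl bonds being inert to the reagent at this temperature.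

Step 7
Reactants: 15 (3S,4R)-3-chloro-4-[(2Z)-3-chlorobut-2-en-1-yl]-3-methyloxolan-2-ol
Product: 17 (2R,4Z)-2-[(2S,3E)-4-bromo-2-chlorobut-3-en-2-yl]-5-chlorohex-4-en-1-ol, via hydroxy aldehyde 16 (not isolated)
Conditions: CrBr2, CHBr3, THF, 0 °C → rt
Reagents that add atoms: bromoform BrC(Br)Br
Why: Takai olefination: the open tautomer 16 of the lactol is intercepted by the gem-dichromium reagent from CHBr3 and Cr(II), whose anti-periplanar elimination gives the (E)-bromoalkene, the all-bromide medium avoids Cl/Br scrambling at C9, the vinylic chloride is inert to Cr(II) without nickel, C7 is quaternary and cannot epimerise, and the temporary ring is opened so that the C6 hydroxyl is set free.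

Step 8
Reactants: 17 (2R,4Z)-2-[(2S,3E)-4-bromo-2-chlorobut-3-en-2-yl]-5-chlorohex-4-en-1-ol
Product: 19 (2R,3S,5R)-3-bromo-5-[(2S,3E)-4-bromo-2-chlorobut-3-en-2-yl]-2-methyloxan-2-ol (target), via chloro-oxane 18 (not isolated)
Conditions: NBS, NaHCO3, MeCN, −20 °C, dark; then H2O, 0 °C → rt
Reagents that add atoms: N-bromosuccinimide O=C1CCC(=O)N1Br; water O
Why: Br+ from NBS adds to C2=C3, the only electron-rich π bond (C8=C9 is deactivated by its own bromine and by the allylic C7–Cl), and the developing positive charge sits on C2, where the chlorine lone pair and the methyl group stabilise it, so that bromine ends up on C3 only. The C6 hydroxyl captures C2 anti to bromine in a 6-endo closure (both alkene carbons end up in the ring; 5-exo attack at C3 would be anti-Markovnikov) to give the α-chloro ether 18, which ionises to the oxocarbenium ion as soon as water is added and gives hemiketal 19 with loss of chloride, so the helper chlorine leaves in the step that uses it. The closest known reaction types are the NBS/water conversion of vinyl chlorides into α-bromo ketones and the bromonium-induced 6-endo etherification of hydroxy alkenes, which is also the way haloperoxidases are thought to build bromo-oxanes. C3 is controlled by C5: anti addition through a chair places Br equatorial, and the chair that keeps the bulky C7 group on C5 equatorial makes Br cis to it (3S). C2 is set under thermodynamic control, since the hemiketal opens and closes freely and the anomeric effect holds OH axial and CH3 equatorial (2R). Because 19 is the all-equatorial isomer and C3 is α to the carbonyl group of the open tautomer, any leakage through capture by external water is drawn to the same product on equilibration.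

**Compound list**

1 | 4-tert-butoxy-4-oxobutanoic acid | CC(C)(C)OC(=O)CCC(=O)O | starting material
2 | (4S)-4-benzyl-1,3-oxazolidin-2-one | O=C1N[C@@H](Cc2ccccc2)CO1 | starting material
3 | 4-tert-butoxy-4-oxobutanoic pivalic anhydride | CC(C)(C)OC(=O)CCC(=O)OC(=O)C(C)(C)C | intermediate
4 | tert-butyl 4-[(4S)-4-benzyl-2-oxo-1,3-oxazolidin-3-yl]-4-oxobutanoate | CC(C)(C)OC(=O)CCC(=O)N1[C@@H](Cc2ccccc2)COC1=O | intermediate
5 | (Z)-1,3-dichlorobut-2-ene | ClC/C=C(/C)Cl | starting material
6 | (Z)-3-chloro-1-iodobut-2-ene | IC/C=C(/C)Cl | intermediate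
7 | sodium (Z)-enolate of 4 | CC(C)(C)OC(=O)C/C=C(\[O-])N1[C@@H](Cc2ccccc2)COC1=O.[Na+] | intermediate
8 | tert-butyl (3S,5Z)-3-{[(4S)-4-benzyl-2-oxo-1,3-oxazolidin-3-yl]carbonyl}-6-chlorohept-5-enoate | CC(C)(C)OC(=O)C[C@H](C/C=C(/C)Cl)C(=O)N1[C@@H](Cc2ccccc2)COC1=O | intermediate
9 | tert-butyl (3S,5Z)-6-chloro-3-(hydroxymethyl)hept-5-enoate | CC(C)(C)OC(=O)C[C@H](C/C=C(/C)Cl)CO | intermediate
10 | (4S)-4-[(2Z)-3-chlorobut-2-en-1-yl]oxolan-2-one | O=C1C[C@H](C/C=C(/C)Cl)CO1 | intermediate
11 | lithium enolate of 10 | [Li+].[O-]C1=C[C@H](C/C=C(/C)Cl)CO1 | intermediate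
12 | (3S,4S)-4-[(2Z)-3-chlorobut-2-en-1-yl]-3-methyloxolan-2-one | C[C@@H]1C(=O)OC[C@H]1C/C=C(/C)Cl | intermediate
13 | lithium enolate of 12 | [Li+].[O-]C1=C(C)[C@H](C/C=C(/C)Cl)CO1 | intermediate
14 | (3S,4R)-3-chloro-4-[(2Z)-3-chlorobut-2-en-1-yl]-3-methyloxolan-2-one | C[C@@]1(Cl)C(=O)OC[C@H]1C/C=C(/C)Cl | intermediate
15 | (3S,4R)-3-chloro-4-[(2Z)-3-chlorobut-2-en-1-yl]-3-methyloxolan-2-ol (anomer mixture) | C[C@@]1(Cl)C(O)OC[C@H]1C/C=C(/C)Cl | intermediate
16 | (2S,3R,5Z)-2,6-dichloro-3-(hydroxymethyl)-2-methylhept-5-enal | C[C@@](Cl)(C=O)[C@@H](CO)C/C=C(/C)Cl | intermediate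
17 | (2R,4Z)-2-[(2S,3E)-4-bromo-2-chlorobut-3-en-2-yl]-5-chlorohex-4-en-1-ol | C[C@@](Cl)(/C=C/Br)[C@@H](CO)C/C=C(/C)Cl | intermediate
18 | (2S,3S,5R)-3-bromo-5-[(2S,3E)-4-bromo-2-chlorobut-3-en-2-yl]-2-chloro-2-methyloxane | C[C@@](Cl)(/C=C/Br)[C@H]1CO[C@@](C)(Cl)[C@@H](Br)C1 | intermediate
19 | (2R,3S,5R)-3-bromo-5-[(2S,3E)-4-bromo-2-chlorobut-3-en-2-yl]-2-methyloxan-2-ol | C[C@@](Cl)(/C=C/Br)[C@H]1CO[C@@](C)(O)[C@@H](Br)C1 | target

Total step count: 8. Longest linear sequence: 8 steps (from 1 or 2 to 19).

**Steps most likely to fail**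

Step 7. The lactol is held closed by the quaternary C7 and may release the free aldehyde too slowly for the gem-dichromium addition. Long contact with Cr(II) also invites reductive loss of the tertiary chloride next to the carbonyl group. The fallback sets out from 14 and comes back at 17.
- The lactone is opened with Me(MeO)NH·HCl/Me3Al to the hydroxy Weinreb amide F1.
- This is silylated at once (TBSCl, imidazole) to the silylated Weinreb amide F2.
- DIBAL-H gives the acyclic silyloxy aldehyde F3, which cannot close to a lactol.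
- Takai bromo-olefination with short contact gives the silyl ether of 17 F4.
- HF·pyridine returns 17.

Step 8. Control at C3 would be eroded in two ways: capture of the cationic intermediate by external nucleophiles instead of the C6 hydroxyl, or unselective delivery of Br+ to the two alkene faces before the chair is organised. The aqueous phase may also start solvolysis of the tertiary allylic chloride. The fallback sets out from 14 and comes back at 19. It closes the ring first and brings in bromine afterwards.
- The vinyl chloride of 14 is hydrolysed with cold concentrated H2SO4 (Wichterle unmasking) to the keto lactone F5.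
- The ketone is masked with ethylene glycol/p-TsOH as the dioxolane lactone F6.
- DIBAL-H gives the dioxolane lactol F7, and Takai bromo-olefination gives the hydroxy ketal F8.
- PPTS in wet acetone removes the dioxolane, and the δ-hydroxy ketone closes by itself to the bromine-free hemiketal F9.
- Pyridinium tribromide in THF then brominates the more substituted enol (C3), and the HBr formed equilibrates C3 through the open keto form to the equatorial bromide 19.

Step 5. Facial selectivity in the delivery of Cl+ may be poor, since the only directing element is a CH2-linked chain on the neighbouring carbon. The fallback sets out from 12 and comes back at 14. Enolate 13 is trapped with TMSCl as the silyl ketene acetal F10. This is chlorinated with NCS under a chiral squaramide hydrogen-bond-donor catalyst. The face is then chosen by the catalyst, in the sense matched to the substrate bias, and not by the substrate alone.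

**Further compounds**

F1 | step 7 | (2S,3R,5Z)-2,6-dichloro-3-(hydroxymethyl)-N-methoxy-N,2-dimethylhept-5-enamide | C[C@@](Cl)(C(=O)N(C)OC)[C@@H](CO)C/C=C(/C)Cl
F2 | step 7 | (2S,3R,5Z)-3-({[tert-butyl(dimethyl)silyl]oxy}methyl)-2,6-dichloro-N-methoxy-N,2-dimethylhept-5-enamide | C[C@@](Cl)(C(=O)N(C)OC)[C@@H](CO[Si](C)(C)C(C)(C)C)C/C=C(/C)Cl
F3 | step 7 | (2S,3R,5Z)-3-({[tert-butyl(dimethyl)silyl]oxy}methyl)-2,6-dichloro-2-methylhept-5-enal | C[C@@](Cl)(C=O)[C@@H](CO[Si](C)(C)C(C)(C)C)C/C=C(/C)Cl
F4 | step 7 | tert-butyl(dimethyl)silyl ether of 17 | C[C@@](Cl)(/C=C/Br)[C@@H](CO[Si](C)(C)C(C)(C)C)C/C=C(/C)Cl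
F5 | step 8 | (3S,4R)-3-chloro-3-methyl-4-(3-oxobutyl)oxolan-2-one | C[C@@]1(Cl)C(=O)OC[C@H]1CCC(C)=O
F6 | step 8 | (3S,4R)-3-chloro-3-methyl-4-[2-(2-methyl-1,3-dioxolan-2-yl)ethyl]oxolan-2-one | C[C@@]1(Cl)C(=O)OC[C@H]1CCC2(C)OCCO2
F7 | step 8 | (3S,4R)-3-chloro-3-methyl-4-[2-(2-methyl-1,3-dioxolan-2-yl)ethyl]oxolan-2-ol (anomer mixture) | C[C@@]1(Cl)C(O)OC[C@H]1CCC2(C)OCCO2
F8 | step 8 | (2R,3S,4E)-5-bromo-3-chloro-3-methyl-2-[2-(2-methyl-1,3-dioxolan-2-yl)ethyl]pent-4-en-1-ol | C[C@@](Cl)(/C=C/Br)[C@@H](CO)CCC1(C)OCCO1
F9 | step 8 | (2R,5R)-5-[(2S,3E)-4-bromo-2-chlorobut-3-en-2-yl]-2-methyloxan-2-ol | C[C@@](Cl)(/C=C/Br)[C@H]1CO[C@@](C)(O)CC1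
F10 | step 5 | {[(4S)-4-[(2Z)-3-chlorobut-2-en-1-yl]-3-methyl-4,5-dihydrofuran-2-yl]oxy}(trimethyl)silane | C[Si](C)(C)OC1=C(C)[C@H](C/C=C(/C)Cl)CO1
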